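**Retrosynthetic overview**

- The C-8 ester is made by invertive (Mitsunobu) acylation of an axial 8β-alcohol with the silyl-protected Roche acid; the allylic C-15 hydroxyl comes from late SeO2 hydroxylation of an isopropenyl group.
- The α-methylene lactone comes from a keto lactone, itself from a trans hydroxy acid; the lactone is the second ring formed.
- The cyclohexane (first ring) is closed at C6–C7 by an intramolecular aldol of a keto aldehyde, after a Stetter acylation of diallyl fumarate has made C7–C8.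
- The C-5/C-10 pair (quaternary carbon with vinyl cis to the C-5 side chain) is set by a dianionic Ireland–Claisen [3,3] rearrangement of an (E)-allyl (R)-3-hydroxybutanoate. The carbinol steers the face and is then erased by oxidation and methylenation.
- C-6, C-7 and C-8 follow from the chair fixed by C-5/C-10 (axial vinyl); C-2′ is bought in the Roche ester.

Convention and assumption: C-labels follow elemane numbering (C-10 quaternary, C-5 to C-9 round the ring, C-11 to C-13 lactone, C-15 the CH2OH carbon); the alkyne, the two hydroxy esters and diallyl fumarate are taken as catalogue chemicals.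

Note on the target: the given SMILES has the C-10 vinyl cis to the C-5 side chain (10R). A thermal Cope rearrangement of an (E,E)-germacranolide gives the trans (10S) isomer, so the route builds C-5/C-10 by the Claisen rearrangement instead. This route is a paper proposal; nothing in it has been run.

**Route**

Step 1
Reactants: 1 1-[(but-3-yn-1-yloxy)methyl]-4-methoxybenzene
Product: 3 (2E)-5-[(4-methoxybenzyl)oxy]-3-methylpent-2-en-1-ol, via alkenylalane 2 (not isolated)
Conditions: AlMe3, Cp2ZrCl2 (20 mol %), CH2Cl2, 0 °C to rt; then n-BuLi, THF, −78 °C; (CH2O)n, −78 °C to rt; aq. work-up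
Reagents that add atoms: trimethylaluminium, C[Al](C)C; formaldehyde (from paraformaldehyde), C=O
Why: Negishi zirconium-catalysed carboalumination adds CH3 and Al syn across the alkyne with Al at the terminus, and the alanate is trapped by formaldehyde with retention, so only the (E)-allylic alcohol forms.

Step 2
Reactants: 3 (2E)-5-[(4-methoxybenzyl)oxy]-3-methylpent-2-en-1-ol; 4 methyl (3R)-3-hydroxybutanoate
Product: 5 (2E)-5-[(4-methoxybenzyl)oxy]-3-methylpent-2-en-1-yl (3R)-3-hydroxybutanoate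
Conditions: [ClBu2SnOSnBu2OH]2 (2 mol %), toluene, 110 °C, 4 Å MS (−MeOH)
Reagents that add atoms: none
Why: Distannoxane-catalysed transesterification is neutral, so the primary allylic alcohol replaces OMe without touching the β-hydroxyl or its stereocentre.

Step 3
Reactants: 5 (2E)-5-[(4-methoxybenzyl)oxy]-3-methylpent-2-en-1-yl (3R)-3-hydroxybutanoate
Product: 7 (2R,3R)-3-hydroxy-2-[(3R)-5-[(4-methoxybenzyl)oxy]-3-methylpent-1-en-3-yl]butanoic acid, via dilithium dianion 6 (not isolated)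
Conditions: LiN(i-Pr)2 (2.3 equiv), THF, −78 °C, then rt to 60 °C; 1 M HCl
Reagents that add atoms: none
Why: Dianionic Ireland–Claisen [3,3]-sigmatropic rearrangement: the lithium-chelated enolate (enolate O cis to the carbinol carbon) reacts through a chair on the face anti to the carbinol methyl, and the (E)-alkene puts its CH3 axial, so C-5 and the quaternary C-10 form together with the target's relative and absolute configuration.

Step 4
Reactants: 7 (2R,3R)-3-hydroxy-2-[(3R)-5-[(4-methoxybenzyl)oxy]-3-methylpent-1-en-3-yl]butanoic acid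
Product: 8 (2S,3R)-2-[(3R)-5-[(4-methoxybenzyl)oxy]-3-methylpent-1-en-3-yl]butane-1,3-diol
Conditions: LiAlH4, THF, 0 °C to rt
Reagents that add atoms: none
Why: Hydride reduction of the carboxylic acid to the primary alcohol removes the C-6 carbonyl so that C-5 cannot epimerise when C-4 is later oxidised.

Step 5
Reactants: 8 (2S,3R)-2-[(3R)-5-[(4-methoxybenzyl)oxy]-3-methylpent-1-en-3-yl]butane-1,3-diol
Product: 9 (2R,3S)-3-[(3R)-5-[(4-methoxybenzyl)oxy]-3-methylpent-1-en-3-yl]-4-[(triethylsilyl)oxy]butan-2-ol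
Conditions: Et3SiCl (1.05 equiv), imidazole, CH2Cl2, −20 °C
Reagents that add atoms: chlorotriethylsilane, CC[Si](Cl)(CC)CC
Why: Silyl ether formation is selective for the primary hydroxyl over the hindered secondary one.

Step 6
Reactants: 9 (2R,3S)-3-[(3R)-5-[(4-methoxybenzyl)oxy]-3-methylpent-1-en-3-yl]-4-[(triethylsilyl)oxy]butan-2-ol
Product: 10 (3S)-3-[(3R)-5-[(4-methoxybenzyl)oxy]-3-methylpent-1-en-3-yl]-4-[(triethylsilyl)oxy]butan-2-one
Conditions: Dess–Martin periodinane, pyridine, CH2Cl2, 0 °C to rt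
Reagents that add atoms: none
Why: Dess–Martin oxidation of the secondary alcohol is neutral, so the α-stereocentre and the β-silyloxy group are not disturbed.

Step 7
Reactants: 10 (3S)-3-[(3R)-5-[(4-methoxybenzyl)oxy]-3-methylpent-1-en-3-yl]-4-[(triethylsilyl)oxy]butan-2-one
Product: 11 triethyl{[(2S)-2-[(3R)-5-[(4-methoxybenzyl)oxy]-3-methylpent-1-en-3-yl]-3-methylbut-3-en-1-yl]oxy}silane
Conditions: Cp2TiMe2 (3 equiv), toluene, 70 °C, dark
Reagents that add atoms: dimethyltitanocene, [CH3-].[CH3-].[Ti+4].c1cc[cH-]c1.c1cc[cH-]c1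
Why: Petasis methylenation is non-basic, so the methyl ketone becomes the isopropenyl group without epimerisation at C-5 or β-elimination of the silyloxy group.

Step 8
Reactants: 11 triethyl{[(2S)-2-[(3R)-5-[(4-methoxybenzyl)oxy]-3-methylpent-1-en-3-yl]-3-methylbut-3-en-1-yl]oxy}silane
Product: 12 (3R)-3-methyl-3-[(2S)-3-methyl-1-[(triethylsilyl)oxy]but-3-en-2-yl]pent-4-en-1-ol
Conditions: DDQ, CH2Cl2/pH 7 buffer, 0 °C
Reagents that add atoms: none
Why: Oxidative cleavage of the 4-methoxybenzyl ether by DDQ leaves the silyl ether and the alkenes untouched.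

Step 9
Reactants: 12 (3R)-3-methyl-3-[(2S)-3-methyl-1-[(triethylsilyl)oxy]but-3-en-2-yl]pent-4-en-1-ol
Product: 13 (3R)-3-methyl-3-[(2S)-3-methyl-1-[(triethylsilyl)oxy]but-3-en-2-yl]pent-4-enal
Conditions: Dess–Martin periodinane, pyridine, CH2Cl2, 0 °C to rt
Reagents that add atoms: none
Why: Dess–Martin oxidation stops cleanly at the aldehyde, which has no α-stereocentre to lose.

Step 10
Reactants: 13 (3R)-3-methyl-3-[(2S)-3-methyl-1-[(triethylsilyl)oxy]but-3-en-2-yl]pent-4-enal; 14 diallyl fumarate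
Product: 15 diallyl 2-{(3R)-3-methyl-3-[(2S)-3-methyl-1-[(triethylsilyl)oxy]but-3-en-2-yl]pent-4-enoyl}butanedioate
Conditions: 3-benzyl-5-(2-hydroxyethyl)-4-methylthiazolium chloride (20 mol %), Et3N (0.6 equiv), dioxane, 80 °C
Reagents that add atoms: none
Why: Stetter reaction: the carbene-derived acyl anion equivalent of the aldehyde adds to the fumarate, making the C7–C8 bond and a β-keto ester whose new centre (C-7) is labile and of no consequence.

Step 11
Reactants: 15 diallyl 2-{(3R)-3-methyl-3-[(2S)-3-methyl-1-[(triethylsilyl)oxy]but-3-en-2-yl]pent-4-enoyl}butanedioate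
Product: 16 diallyl 2-{(3R)-3-[(2S)-1-hydroxy-3-methylbut-3-en-2-yl]-3-methylpent-4-enoyl}butanedioate
Conditions: HF·pyridine, pyridine, THF, 0 °C
Reagents that add atoms: none
Why: Fluoride desilylation frees the primary alcohol without the ketal formation that acidic methanol would cause.

Step 12
Reactants: 16 diallyl 2-{(3R)-3-[(2S)-1-hydroxy-3-methylbut-3-en-2-yl]-3-methylpent-4-enoyl}butanedioate
Product: 18 allyl (2R,3S,4R)-1-[2-(allyloxy)-2-oxoethyl]-4-ethenyl-2-hydroxy-4-methyl-6-oxo-3-(prop-1-en-2-yl)cyclohexane-1-carboxylate, via keto aldehyde 17 (not isolated)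
Conditions: TEMPO (10 mol %), PhI(OAc)2, CH2Cl2, rt; then Et3N (0.3 equiv), 0 °C
Reagents that add atoms: none
Why: TEMPO oxidation then intramolecular aldol addition of the acidic β-keto ester carbon closes the six-membered ring reversibly, and the 6-OH settles equatorial (α) because an axial OH would be syn-axial to the C-10 vinyl group; the quaternary C-7 cannot dehydrate.

Step 13
Reactants: 18 allyl (2R,3S,4R)-1-[2-(allyloxy)-2-oxoethyl]-4-ethenyl-2-hydroxy-4-methyl-6-oxo-3-(prop-1-en-2-yl)cyclohexane-1-carboxylate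
Product: 21 (3aS,6R,7S,7aR)-6-ethenyl-6-methyl-7-(prop-1-en-2-yl)tetrahydro-1-benzofuran-2,4(3H,5H)-dione, via diacid 19 (not isolated), via hydroxy keto acid 20 (not isolated)
Conditions: Pd(OAc)2 (5 mol %), PPh3, HCO2H, Et3N, THF, rt; then PPTS (cat.), toluene, 40 °C
Reagents that add atoms: none
Why: Tsuji deallylation and decarboxylation of the β-keto acid leave C-7 free to equilibrate to the equatorial CH2CO2H (trans to 6-OH), and lactonisation then gives the trans-fused γ-lactone, which is reduced at once to avoid C-7 epimerisation.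

Step 14
Reactants: 21 (3aS,6R,7S,7aR)-6-ethenyl-6-methyl-7-(prop-1-en-2-yl)tetrahydro-1-benzofuran-2,4(3H,5H)-dione
Product: 22 (3aR,4R,6R,7S,7aR)-6-ethenyl-4-hydroxy-6-methyl-7-(prop-1-en-2-yl)hexahydro-1-benzofuran-2(3H)-one
Conditions: LiBH(s-Bu)3, THF, −78 °C; AcOH quench at −78 °C
Reagents that add atoms: none
Why: Ketone reduction with a bulky hydride occurs by equatorial attack, reinforced by the syn-axial C-10 vinyl group blocking the axial face, and gives the axial 8β-alcohol.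

Step 15
Reactants: 22 (3aR,4R,6R,7S,7aR)-6-ethenyl-4-hydroxy-6-methyl-7-(prop-1-en-2-yl)hexahydro-1-benzofuran-2(3H)-one
Product: 25 (3aR,4R,6R,7S,7aR)-6-ethenyl-4-hydroxy-6-methyl-3-methylidene-7-(prop-1-en-2-yl)hexahydro-1-benzofuran-2(3H)-one, via Mannich base 23 (not isolated), via ammonium iodide 24 (not isolated)
Conditions: LiN(i-Pr)2 (2.3 equiv), THF, −78 °C; CH2=NMe2+ I−, −78 to −20 °C; H2O; then MeI, MeOH, rt; then aq. NaHCO3, CH2Cl2
Reagents that add atoms: N,N-dimethylmethyleneiminium iodide, C=[N+](C)C.[I-]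
Why: Mannich reaction of the alkoxide–lactone enolate dianion followed by quaternisation and Hofmann-type elimination installs the α-methylene group; forming the enolate at once keeps the alkoxide from attacking the lactone.

Step 16
Reactants: 26 methyl (2R)-3-hydroxy-2-methylpropanoate
Product: 27 methyl (2R)-3-[(tert-butyldimethylsilyl)oxy]-2-methylpropanoate
Conditions: t-BuMe2SiCl, imidazole, DMF, rt
Reagents that add atoms: tert-butylchlorodimethylsilane, CC(C)(C)[Si](C)(C)Cl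
Why: Standard silyl protection of the primary alcohol leaves the bought stereocentre untouched.

Step 17
Reactants: 27 methyl (2R)-3-[(tert-butyldimethylsilyl)oxy]-2-methylpropanoate
Product: 28 (2R)-3-[(tert-butyldimethylsilyl)oxy]-2-methylpropanoic acid
Conditions: LiOH, THF/H2O, 0 °C to rt; 1 M HCl to pH 3
Reagents that add atoms: lithium hydroxide, [Li+].[OH-]
Why: Mild saponification of the methyl ester proceeds without racemisation of the α-centre.

Step 18
Reactants: 25 (3aR,4R,6R,7S,7aR)-6-ethenyl-4-hydroxy-6-methyl-3-methylidene-7-(prop-1-en-2-yl)hexahydro-1-benzofuran-2(3H)-one; 28 (2R)-3-[(tert-butyldimethylsilyl)oxy]-2-methylpropanoic acid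
Product: 29 (3aR,4S,6R,7S,7aR)-6-ethenyl-6-methyl-3-methylidene-2-oxo-7-(prop-1-en-2-yl)octahydro-1-benzofuran-4-yl (2R)-3-[(tert-butyldimethylsilyl)oxy]-2-methylpropanoate
Conditions: PPh3, DIAD, toluene, 0 °C to rt
Reagents that add atoms: none
Why: Mitsunobu esterification displaces the activated axial 8β-oxygen by SN2 with inversion and so gives the equatorial 8α-ester; the acid's α-centre is not enolised.

Step 19
Reactants: 29 (3aR,4S,6R,7S,7aR)-6-ethenyl-6-methyl-3-methylidene-2-oxo-7-(prop-1-en-2-yl)octahydro-1-benzofuran-4-yl (2R)-3-[(tert-butyldimethylsilyl)oxy]-2-methylpropanoate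
Product: 30 (3aR,4S,6R,7R,7aR)-6-ethenyl-7-(3-hydroxyprop-1-en-2-yl)-6-methyl-3-methylidene-2-oxooctahydro-1-benzofuran-4-yl (2R)-3-[(tert-butyldimethylsilyl)oxy]-2-methylpropanoate
Conditions: SeO2 (0.3 equiv), t-BuOOH, CH2Cl2, 0 °C to rt
Reagents that add atoms: tert-butyl hydroperoxide, CC(C)(C)OO
Why: SeO2-catalysed allylic hydroxylation (ene reaction then [2,3] shift) attacks the isopropenyl methyl, the only reactive allylic C–H (the vinyl group has none and the lactone methylene is electron-poor).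

Step 20
Reactants: 30 (3aR,4S,6R,7R,7aR)-6-ethenyl-7-(3-hydroxyprop-1-en-2-yl)-6-methyl-3-methylidene-2-oxooctahydro-1-benzofuran-4-yl (2R)-3-[(tert-butyldimethylsilyl)oxy]-2-methylpropanoate
Product: 31 (3aR,4S,6R,7R,7aR)-6-ethenyl-7-(3-hydroxyprop-1-en-2-yl)-6-methyl-3-methylidene-2-oxooctahydro-1-benzofuran-4-yl (2R)-3-hydroxy-2-methylpropanoate
Conditions: HF·pyridine, pyridine, THF, 0 °C to rt
Reagents that add atoms: none
Why: Buffered fluoride desilylation removes the silyl ether without base, so the ester, the lactone and the methylene group survive.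

**Compound list**

1 | 1-[(but-3-yn-1-yloxy)methyl]-4-methoxybenzene | C#CCCOCc1ccc(OC)cc1 | starting material
2 | [(1E)-4-[(4-methoxybenzyl)oxy]-2-methylbut-1-en-1-yl]dimethylalane | C[Al](C)/C=C(\C)CCOCc1ccc(OC)cc1 | intermediate
3 | (2E)-5-[(4-methoxybenzyl)oxy]-3-methylpent-2-en-1-ol | OC/C=C(\C)CCOCc1ccc(OC)cc1 | intermediate
4 | methyl (3R)-3-hydroxybutanoate | C[C@@H](O)CC(=O)OC | starting material
5 | (2E)-5-[(4-methoxybenzyl)oxy]-3-methylpent-2-en-1-yl (3R)-3-hydroxybutanoate | C[C@@H](O)CC(=O)OC/C=C(\C)CCOCc1ccc(OC)cc1 | intermediate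
6 | dilithium alkoxide–enolate of 5 (chelated, enolate O cis to the carbinol carbon) | C[C@@H]([O-])/C=C(\[O-])OC/C=C(\C)CCOCc1ccc(OC)cc1.[Li+].[Li+] | intermediate
7 | (2R,3R)-3-hydroxy-2-[(3R)-5-[(4-methoxybenzyl)oxy]-3-methylpent-1-en-3-yl]butanoic acid | C=C[C@@]([C@@H](C(=O)O)[C@@H](C)O)(C)CCOCc1ccc(OC)cc1 | intermediate
8 | (2S,3R)-2-[(3R)-5-[(4-methoxybenzyl)oxy]-3-methylpent-1-en-3-yl]butane-1,3-diol | C=C[C@@]([C@@H](CO)[C@@H](C)O)(C)CCOCc1ccc(OC)cc1 | intermediate
9 | (2R,3S)-3-[(3R)-5-[(4-methoxybenzyl)oxy]-3-methylpent-1-en-3-yl]-4-[(triethylsilyl)oxy]butan-2-ol | C=C[C@@]([C@@H](CO[Si](CC)(CC)CC)[C@@H](C)O)(C)CCOCc1ccc(OC)cc1 | intermediate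
10 | (3S)-3-[(3R)-5-[(4-methoxybenzyl)oxy]-3-methylpent-1-en-3-yl]-4-[(triethylsilyl)oxy]butan-2-one | C=C[C@@]([C@@H](CO[Si](CC)(CC)CC)C(C)=O)(C)CCOCc1ccc(OC)cc1 | intermediate
11 | triethyl{[(2S)-2-[(3R)-5-[(4-methoxybenzyl)oxy]-3-methylpent-1-en-3-yl]-3-methylbut-3-en-1-yl]oxy}silane | C=C[C@@]([C@@H](CO[Si](CC)(CC)CC)C(C)=C)(C)CCOCc1ccc(OC)cc1 | intermediate
12 | (3R)-3-methyl-3-[(2S)-3-methyl-1-[(triethylsilyl)oxy]but-3-en-2-yl]pent-4-en-1-ol | C=C[C@@]([C@@H](CO[Si](CC)(CC)CC)C(C)=C)(C)CCO | intermediate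
13 | (3R)-3-methyl-3-[(2S)-3-methyl-1-[(triethylsilyl)oxy]but-3-en-2-yl]pent-4-enal | C=C[C@@]([C@@H](CO[Si](CC)(CC)CC)C(C)=C)(C)CC=O | intermediate
14 | diallyl fumarate | C=CCOC(=O)/C=C/C(=O)OCC=C | starting material
15 | diallyl 2-{(3R)-3-methyl-3-[(2S)-3-methyl-1-[(triethylsilyl)oxy]but-3-en-2-yl]pent-4-enoyl}butanedioate (both epimers at the succinate carbon) | C=C[C@@]([C@@H](CO[Si](CC)(CC)CC)C(C)=C)(C)CC(=O)C(CC(=O)OCC=C)C(=O)OCC=C | intermediate
16 | diallyl 2-{(3R)-3-[(2S)-1-hydroxy-3-methylbut-3-en-2-yl]-3-methylpent-4-enoyl}butanedioate | C=C[C@@]([C@@H](CO)C(C)=C)(C)CC(=O)C(CC(=O)OCC=C)C(=O)OCC=C | intermediate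
17 | diallyl 2-{(3R)-3-methyl-3-[(2S)-3-methyl-1-oxobut-3-en-2-yl]pent-4-enoyl}butanedioate | C=C[C@@]([C@@H](C=O)C(C)=C)(C)CC(=O)C(CC(=O)OCC=C)C(=O)OCC=C | intermediate
18 | allyl (2R,3S,4R)-1-[2-(allyloxy)-2-oxoethyl]-4-ethenyl-2-hydroxy-4-methyl-6-oxo-3-(prop-1-en-2-yl)cyclohexane-1-carboxylate (either configuration at C-1) | C=C[C@@]1(C)CC(=O)C(CC(=O)OCC=C)(C(=O)OCC=C)[C@H](O)[C@H]1C(C)=C | intermediate
19 | (2R,3S,4R)-1-(carboxymethyl)-4-ethenyl-2-hydroxy-4-methyl-6-oxo-3-(prop-1-en-2-yl)cyclohexane-1-carboxylic acid | C=C[C@@]1(C)CC(=O)C(CC(=O)O)(C(=O)O)[C@H](O)[C@H]1C(C)=C | intermediate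
20 | [(1S,2R,3S,4R)-4-ethenyl-2-hydroxy-4-methyl-6-oxo-3-(prop-1-en-2-yl)cyclohexyl]acetic acid | C=C[C@@]1(C)CC(=O)[C@@H](CC(=O)O)[C@H](O)[C@H]1C(C)=C | intermediate
21 | (3aS,6R,7S,7aR)-6-ethenyl-6-methyl-7-(prop-1-en-2-yl)tetrahydro-1-benzofuran-2,4(3H,5H)-dione | C=C[C@@]1(C)CC(=O)[C@H]2CC(=O)O[C@@H]2[C@H]1C(C)=C | intermediate
22 | (3aR,4R,6R,7S,7aR)-6-ethenyl-4-hydroxy-6-methyl-7-(prop-1-en-2-yl)hexahydro-1-benzofuran-2(3H)-one | C=C[C@@]1(C)C[C@@H](O)[C@H]2CC(=O)O[C@@H]2[C@H]1C(C)=C | intermediate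
23 | (3aR,4R,6R,7S,7aR)-3-[(dimethylamino)methyl]-6-ethenyl-4-hydroxy-6-methyl-7-(prop-1-en-2-yl)hexahydro-1-benzofuran-2(3H)-one (C-3 epimers) | C=C[C@@]1(C)C[C@@H](O)[C@H]2C(CN(C)C)C(=O)O[C@@H]2[C@H]1C(C)=C | intermediate
24 | N-methyl ammonium iodide of 23 | C=C[C@@]1(C)C[C@@H](O)[C@H]2C(C[N+](C)(C)C)C(=O)O[C@@H]2[C@H]1C(C)=C.[I-] | intermediate
25 | (3aR,4R,6R,7S,7aR)-6-ethenyl-4-hydroxy-6-methyl-3-methylidene-7-(prop-1-en-2-yl)hexahydro-1-benzofuran-2(3H)-one | C=C[C@@]1(C)C[C@@H](O)[C@H]2C(=C)C(=O)O[C@@H]2[C@H]1C(C)=C | intermediate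
26 | methyl (2R)-3-hydroxy-2-methylpropanoate | COC(=O)[C@H](C)CO | starting material
27 | methyl (2R)-3-[(tert-butyldimethylsilyl)oxy]-2-methylpropanoate | COC(=O)[C@H](C)CO[Si](C)(C)C(C)(C)C | intermediate
28 | (2R)-3-[(tert-butyldimethylsilyl)oxy]-2-methylpropanoic acid | OC(=O)[C@H](C)CO[Si](C)(C)C(C)(C)C | intermediate
29 | (3aR,4S,6R,7S,7aR)-6-ethenyl-6-methyl-3-methylidene-2-oxo-7-(prop-1-en-2-yl)octahydro-1-benzofuran-4-yl (2R)-3-[(tert-butyldimethylsilyl)oxy]-2-methylpropanoate | C=C[C@@]1(C)C[C@H](OC(=O)[C@H](C)CO[Si](C)(C)C(C)(C)C)[C@H]2C(=C)C(=O)O[C@@H]2[C@H]1C(C)=C | intermediate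
30 | (3aR,4S,6R,7R,7aR)-6-ethenyl-7-(3-hydroxyprop-1-en-2-yl)-6-methyl-3-methylidene-2-oxooctahydro-1-benzofuran-4-yl (2R)-3-[(tert-butyldimethylsilyl)oxy]-2-methylpropanoate | C=C[C@@]1(C)C[C@H](OC(=O)[C@H](C)CO[Si](C)(C)C(C)(C)C)[C@H]2C(=C)C(=O)O[C@@H]2[C@H]1C(=C)CO | intermediate
31 | (3aR,4S,6R,7R,7aR)-6-ethenyl-7-(3-hydroxyprop-1-en-2-yl)-6-methyl-3-methylidene-2-oxooctahydro-1-benzofuran-4-yl (2R)-3-hydroxy-2-methylpropanoate | C=C[C@@]1(C)C[C@H](OC(=O)[C@H](C)CO)[C@H]2C(=C)C(=O)O[C@@H]2[C@H]1C(=C)CO | target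

**Step count**

Total: 20 steps. Longest linear sequence: 18 steps (steps 1 to 15, then 18 to 20).

**Steps most likely to fail, with fallbacks**

Step 12 is the first risk: triethylamine may move the β,γ-unsaturated aldehyde 17 into conjugation or epimerise C-5 before the ring closes. The fallback sets out from 16 and returns at 18. Alcohol 16 is oxidised as before but 17 is isolated and brominated at the activated succinate carbon with N-bromosuccinimide in CH2Cl2 at 0 °C, giving the bromo keto aldehyde F1. SmI2 in THF at −78 °C then turns the C–Br bond into a samarium enolate, which adds to the aldehyde in an intramolecular Reformatsky-type aldol and gives 18 with no amine base present.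

Step 18 is the second risk: the axial alcohol 25 is hindered and may eliminate rather than invert. The fallback sets out from 21 and returns at 29, acylating with retention instead. Ketone 21 is reduced with NaBH4 and CeCl3·7H2O in MeOH at −78 °C (small hydride, axial attack), and the equatorial 8α-alcohol F2 is separated from 22. It is carried through the sequence of step 15, by way of the Mannich base F3 and the ammonium iodide F4, to the 8α-hydroxy methylene lactone F5. F5 is esterified with acid 28 using 2,4,6-trichlorobenzoyl chloride, Et3N and DMAP in toluene to give 29.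

Step 19 is the third risk: SeO2 may over-oxidise to the enal or give low conversion. The fallback sets out from 29 and returns at 30. A Schenck ene reaction of 29 with singlet oxygen (O2, tetraphenylporphyrin, visible light, CH2Cl2, 0 °C) takes a hydrogen from the isopropenyl methyl and gives the allylic hydroperoxide F6, which PPh3 reduces to 30.

**Further compounds**

F1 | step 12 | diallyl 2-bromo-2-{(3R)-3-methyl-3-[(2S)-3-methyl-1-oxobut-3-en-2-yl]pent-4-enoyl}butanedioate | C=C[C@@]([C@@H](C=O)C(C)=C)(C)CC(=O)C(Br)(CC(=O)OCC=C)C(=O)OCC=C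
F2 | step 18 | (3aR,4S,6R,7S,7aR)-6-ethenyl-4-hydroxy-6-methyl-7-(prop-1-en-2-yl)hexahydro-1-benzofuran-2(3H)-one | C=C[C@@]1(C)C[C@H](O)[C@H]2CC(=O)O[C@@H]2[C@H]1C(C)=C
F3 | step 18 | (3aR,4S,6R,7S,7aR)-3-[(dimethylamino)methyl]-6-ethenyl-4-hydroxy-6-methyl-7-(prop-1-en-2-yl)hexahydro-1-benzofuran-2(3H)-one (C-3 epimers) | C=C[C@@]1(C)C[C@H](O)[C@H]2C(CN(C)C)C(=O)O[C@@H]2[C@H]1C(C)=C
F4 | step 18 | N-methyl ammonium iodide of F3 | C=C[C@@]1(C)C[C@H](O)[C@H]2C(C[N+](C)(C)C)C(=O)O[C@@H]2[C@H]1C(C)=C.[I-]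
F5 | step 18 | (3aR,4S,6R,7S,7aR)-6-ethenyl-4-hydroxy-6-methyl-3-methylidene-7-(prop-1-en-2-yl)hexahydro-1-benzofuran-2(3H)-one | C=C[C@@]1(C)C[C@H](O)[C@H]2C(=C)C(=O)O[C@@H]2[C@H]1C(C)=C
F6 | step 19 | (3aR,4S,6R,7R,7aR)-6-ethenyl-7-(3-hydroperoxyprop-1-en-2-yl)-6-methyl-3-methylidene-2-oxooctahydro-1-benzofuran-4-yl (2R)-3-[(tert-butyldimethylsilyl)oxy]-2-methylpropanoate | C=C[C@@]1(C)C[C@H](OC(=O)[C@H](C)CO[Si](C)(C)C(C)(C)C)[C@H]2C(=C)C(=O)O[C@@H]2[C@H]1C(=C)COO
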